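**Strategy.** The terminal flavan unit is traced back to a five-membered lactol. Its ring C (O1, C2, C3, C4, C4a, C8a) is made by inserting C2, already carrying ring B, between O1 and the anomeric carbon (future C3) of 4,6-bis(benzyloxy)-2,3-dihydrobenzofuran-2-ol. In one operation, a chiral benzylic sulfonium ylide epoxidises the ring-opened lactol and the phenol recloses 6-endo. This unites the ring A and ring B fragments, forms C2–C3 and O1–C2, sets C2 and expands the ring from five to six atoms. The resulting tetra-O-benzyl flavan-3-ol, after inversion at C3, is the single building block for all three units, which are joined by bromine-capped 4β→6 Friedel–Crafts couplings.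

Key step: step 5

Remark: the (1S,4S,5S) antipode of isothiocineole is assumed to be the one whose benzylic ylide gives the (S)-configured aryl-bearing epoxide carbon; if the sense of induction is the opposite, its mirror image is used and nothing else changes.

**Step 1**
Reactants: 1 [3,4-bis(benzyloxy)phenyl]methanol; 2 (1S,4S,5S)-isothiocineole
Product: 3 (1S,4S,5S)-6-[3,4-bis(benzyloxy)benzyl]-4,7,7-trimethyl-6-thiabicyclo[3.2.1]octan-6-ium tetrafluoroborate (benzyl on the exo face of sulfur)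
Conditions: HBF4·OEt2, CH2Cl2, 0 °C → rt
Reagents that add atoms: tetrafluoroboric acid, [H+].F[B-](F)(F)F
Why: Acid ionises the electron-rich benzylic alcohol and the sulfide captures the cation on its exposed lone pair (sulfonium salt formation by S-alkylation), which should give one crystalline, non-nucleophilic-anion salt.

**Step 2**
Reactants: 4 3,5-bis(benzyloxy)phenol
Product: 5 1-(allyloxy)-3,5-bis(benzyloxy)benzene
Conditions: allyl bromide, K2CO3, acetone, reflux
Reagents that add atoms: allyl bromide, C=CCBr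
Why: Williamson ether synthesis on the only free phenol.

**Step 3**
Reactants: 5 1-(allyloxy)-3,5-bis(benzyloxy)benzene
Product: 6 2-allyl-3,5-bis(benzyloxy)phenol
Conditions: PhNEt2, 190 °C
Reagents that add atoms: none
Why: Aromatic Claisen rearrangement ([3,3]); the two ortho positions are equivalent by symmetry, so a single product is expected.

**Step 4**
Reactants: 6 2-allyl-3,5-bis(benzyloxy)phenol
Product: 7 4,6-bis(benzyloxy)-2,3-dihydro-1-benzofuran-2-ol (lactol, hemiacetal epimers)
Conditions: OsO4 (cat.), NaIO4, 2,6-lutidine, 1,4-dioxane/H2O, rt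
Reagents that add atoms: sodium periodate, [Na+].[O-]I(=O)(=O)=O (oxygen relayed by catalytic osmium tetroxide, O=[Os](=O)(=O)=O)
Why: Lemieux–Johnson oxidative cleavage gives the 2-hydroxyarylacetaldehyde, which should close spontaneously to the five-membered lactol (5-exo-trig hemiacetal formation).

**Step 5**
Reactants: 7 4,6-bis(benzyloxy)-2,3-dihydro-1-benzofuran-2-ol; 3 sulfonium tetrafluoroborate
Product: 10 (2R,3S)-5,7-bis(benzyloxy)-2-[3,4-bis(benzyloxy)phenyl]chroman-3-ol (5,7,3',4'-tetra-O-benzyl-(+)-catechin), via hydroxy aldehyde 8 (not isolated), via epoxy phenol 9 (not isolated)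
Conditions: 3 + KOt-Bu (1.2 equiv), THF, −78 °C; add 7 + KOt-Bu (1.0 equiv); then TsOH·H2O (1.5 equiv), −78 → 0 °C
Reagents that add atoms: none
Why: Deprotonation opens lactol 7 to the phenoxide of aldehyde 8 (ring–chain tautomerism), the pre-formed benzylic ylide adds to the aldehyde, and the anti betaine closes (3-exo-tet) to trans-epoxy phenol 9 with release of sulfide 2; acid then triggers 6-endo-tet attack of the phenol on the aryl-activated benzylic epoxide carbon with inversion, so the ylide carbon ends up inserted between O1 and the former anomeric carbon. The closest known reaction type is the Corey–Chaykovsky-type homologative annulation of lactols and cyclic hemiaminals with semi-stabilised sulfur ylides to 2-aryl-3-hydroxy six-membered heterocycles. C2 is controlled by the sulfide, which fixes the ylide conformation and shields one face of the ylide carbon, together with the invertive opening; C3 follows from anti-betaine formation (trans-epoxide) and is erased in step 6, so any cis-epoxide that opens with inversion (giving 12) converges on the same (2R)-ketone. The step needs 6-endo over 5-exo opening and ylide addition over enolisation of 8: the first is secured by forming the epoxide at −78 °C in aprotic medium and opening it only under acid, where the electron-rich aryl group directs attack to the benzylic carbon; the second is secured by pre-forming the ylide so that neither free base nor alkylating sulfonium salt meets the phenoxide aldehyde.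

**Step 6**
Reactants: 10 tetra-O-benzyl-(+)-catechin
Product: 11 (2R)-5,7-bis(benzyloxy)-2-[3,4-bis(benzyloxy)phenyl]chroman-3-one
Conditions: Dess–Martin periodinane, wet CH2Cl2, rt
Reagents that add atoms: none
Why: Dess–Martin oxidation of the secondary alcohol under near-neutral conditions should leave the C2 stereocentre intact.

**Step 7**
Reactants: 11 (2R)-flavan-3-one
Product: 12 (2R,3R)-5,7-bis(benzyloxy)-2-[3,4-bis(benzyloxy)phenyl]chroman-3-ol (5,7,3',4'-tetra-O-benzyl-(−)-epicatechin)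
Conditions: Li[BH(s-Bu)3], THF, −78 °C; then H2O
Reagents that add atoms: none
Why: Substrate-controlled hydride reduction: the bulky borohydride attacks the ketone face opposite the 2-aryl group, which should give the 2,3-cis (3R) alcohol.

**Step 8**
Reactants: 12 tetra-O-benzyl-(−)-epicatechin
Product: 13 (2R,3R)-8-bromo-5,7-bis(benzyloxy)-2-[3,4-bis(benzyloxy)phenyl]chroman-3-ol
Conditions: NBS (1.0 equiv), CH2Cl2, −78 °C → rt
Reagents that add atoms: N-bromosuccinimide, O=C1CCC(=O)N1Br
Why: Electrophilic aromatic bromination at C8, the more accessible and more nucleophilic of the two free ring A positions, leaves C6 as the only nucleophilic carbon.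

**Step 9**
Reactants: 12 tetra-O-benzyl-(−)-epicatechin
Product: 14 (2R,3R,4S)-5,7-bis(benzyloxy)-2-[3,4-bis(benzyloxy)phenyl]-4-(2-ethoxyethoxy)chroman-3-ol (4β, 3,4-trans)
Conditions: DDQ, HOCH2CH2OEt, CH2Cl2, rt
Reagents that add atoms: 2-ethoxyethanol, CCOCCO
Why: DDQ benzylic oxidation (hydride abstraction at C4) gives a ring A-stabilised cation that the alcohol traps anti to the axial 3-hydroxyl, which sets 4β.

**Step 10**
Reactants: 14 4β-(2-ethoxyethoxy) monomer
Product: 15 (2R,3R,4S)-6,8-dibromo-5,7-bis(benzyloxy)-2-[3,4-bis(benzyloxy)phenyl]-4-(2-ethoxyethoxy)chroman-3-ol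
Conditions: NBS (2.1 equiv), CH2Cl2, 0 °C → rt
Reagents that add atoms: N-bromosuccinimide, O=C1CCC(=O)N1Br
Why: Twofold electrophilic aromatic bromination caps both nucleophilic ring A positions of the future top unit, so this electrophile cannot condense with itself.

**Step 11**
Reactants: 15 dibromo electrophile; 13 8-bromo nucleophile (in excess)
Product: 16 6,8-dibromo-tetra-O-benzyl-epicatechin-(4β→6)-8-bromo-tetra-O-benzyl-epicatechin
Conditions: Me3SiOTf (cat.), CH2Cl2, −78 °C
Reagents that add atoms: none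
Why: Lewis acid ionisation of the C4 acetal-type ether and Friedel–Crafts C-arylation; C6 is the only free nucleophilic carbon of 13, and attack anti to the axial 3-hydroxyl of the cation should give the 4β (3,4-trans) bond.

**Step 12**
Reactants: 16 protected dimer
Product: 17 6,8-dibromo-tetra-O-benzyl-epicatechin-(4β→6)-8-bromo-4β-(2-ethoxyethoxy)-tetra-O-benzyl-epicatechin
Conditions: DDQ, HOCH2CH2OEt, CH2Cl2, rt
Reagents that add atoms: 2-ethoxyethanol, CCOCCO
Why: DDQ benzylic oxidation at the only remaining C4 methylene (lower unit), trapped trans to its 3-hydroxyl as in step 9.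

**Step 13**
Reactants: 17 dimeric electrophile; 13 8-bromo nucleophile (in excess)
Product: 18 6,8-dibromo-tetra-O-benzyl-epicatechin-(4β→6)-8-bromo-tetra-O-benzyl-epicatechin-(4β→6)-8-bromo-tetra-O-benzyl-epicatechin
Conditions: Me3SiOTf (cat.), CH2Cl2, −78 °C
Reagents that add atoms: none
Why: Second Friedel–Crafts C-arylation of the flavan-4-yl cation; the fully capped dimer has no nucleophilic site, so only C6 of 13 can react, again anti to the 3-hydroxyl (4β).

**Step 14**
Reactants: 18 protected trimer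
Product: 19 epicatechin-(4β→6)-epicatechin-(4β→6)-epicatechin (target)
Conditions: H2 (1 atm), Pd(OH)2/C, Et3N, THF/MeOH/H2O, rt
Reagents that add atoms: none
Why: Catalytic hydrogenolysis should cleave the twelve benzyl ethers and the four aryl C–Br bonds in one operation, the amine buffering the HBr so the acid-labile interflavan bonds survive.

**Compound list**
1 | [3,4-bis(benzyloxy)phenyl]methanol | OCc1ccc(OCc2ccccc2)c(OCc2ccccc2)c1 | starting material
2 | (1S,4S,5S)-4,7,7-trimethyl-6-thiabicyclo[3.2.1]octane (isothiocineole) | C[C@H]1CC[C@H]2C[C@@H]1SC2(C)C | starting material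
3 | (1S,4S,5S)-6-[3,4-bis(benzyloxy)benzyl]-4,7,7-trimethyl-6-thiabicyclo[3.2.1]octan-6-ium tetrafluoroborate (exo S-benzyl) | C[C@H]1CC[C@H]2C[C@@H]1[S@+](Cc1ccc(OCc3ccccc3)c(OCc3ccccc3)c1)C2(C)C.F[B-](F)(F)F | intermediate
4 | 3,5-bis(benzyloxy)phenol | Oc1cc(OCc2ccccc2)cc(OCc2ccccc2)c1 | starting material
5 | 1-(allyloxy)-3,5-bis(benzyloxy)benzene | C=CCOc1cc(OCc2ccccc2)cc(OCc2ccccc2)c1 | intermediate
6 | 2-allyl-3,5-bis(benzyloxy)phenol | C=CCc1c(O)cc(OCc2ccccc2)cc1OCc1ccccc1 | intermediate
7 | 4,6-bis(benzyloxy)-2,3-dihydro-1-benzofuran-2-ol | OC1Cc2c(OCc3ccccc3)cc(OCc3ccccc3)cc2O1 | intermediate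
8 | 2-[2,4-bis(benzyloxy)-6-hydroxyphenyl]acetaldehyde (present as its potassium phenoxide) | O=CCc1c(O)cc(OCc2ccccc2)cc1OCc1ccccc1 | intermediate
9 | 3,5-bis(benzyloxy)-2-{[(2S,3S)-3-[3,4-bis(benzyloxy)phenyl]oxiran-2-yl]methyl}phenol | Oc1cc(OCc2ccccc2)cc(OCc2ccccc2)c1C[C@@H]1O[C@H]1c1ccc(OCc2ccccc2)c(OCc2ccccc2)c1 | intermediate
10 | (2R,3S)-5,7-bis(benzyloxy)-2-[3,4-bis(benzyloxy)phenyl]chroman-3-ol | C(c4ccccc4)Oc1cc(OCc4ccccc4)c2c(c1)O[C@H](c1ccc(OCc4ccccc4)c(OCc4ccccc4)c1)[C@@H](O)C2 | intermediate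
11 | (2R)-5,7-bis(benzyloxy)-2-[3,4-bis(benzyloxy)phenyl]chroman-3-one | C(c4ccccc4)Oc1cc(OCc4ccccc4)c2c(c1)O[C@H](c1ccc(OCc4ccccc4)c(OCc4ccccc4)c1)C(=O)C2 | intermediate
12 | (2R,3R)-5,7-bis(benzyloxy)-2-[3,4-bis(benzyloxy)phenyl]chroman-3-ol | C(c4ccccc4)Oc1cc(OCc4ccccc4)c2c(c1)O[C@H](c1ccc(OCc4ccccc4)c(OCc4ccccc4)c1)[C@H](O)C2 | intermediate
13 | (2R,3R)-8-bromo-5,7-bis(benzyloxy)-2-[3,4-bis(benzyloxy)phenyl]chroman-3-ol | C(c4ccccc4)Oc1cc(OCc4ccccc4)c2c(c1Br)O[C@H](c1ccc(OCc4ccccc4)c(OCc4ccccc4)c1)[C@H](O)C2 | intermediate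
14 | (2R,3R,4S)-5,7-bis(benzyloxy)-2-[3,4-bis(benzyloxy)phenyl]-4-(2-ethoxyethoxy)chroman-3-ol | C(c4ccccc4)Oc1cc(OCc4ccccc4)c2c(c1)O[C@H](c1ccc(OCc4ccccc4)c(OCc4ccccc4)c1)[C@H](O)[C@H]2OCCOCC | intermediate
15 | (2R,3R,4S)-6,8-dibromo-5,7-bis(benzyloxy)-2-[3,4-bis(benzyloxy)phenyl]-4-(2-ethoxyethoxy)chroman-3-ol | C(c4ccccc4)Oc1c(Br)c(OCc4ccccc4)c2c(c1Br)O[C@H](c1ccc(OCc4ccccc4)c(OCc4ccccc4)c1)[C@H](O)[C@H]2OCCOCC | intermediate
16 | 6,8-dibromo-tetra-O-benzyl-epicatechin-(4β→6)-8-bromo-tetra-O-benzyl-epicatechin | C(c4ccccc4)Oc1c(Br)c(OCc4ccccc4)c2c(c1Br)O[C@H](c1ccc(OCc4ccccc4)c(OCc4ccccc4)c1)[C@H](O)[C@H]2c1c(OCc4ccccc4)c(Br)c2c(c1OCc4ccccc4)C[C@@H](O)[C@@H](c1ccc(OCc4ccccc4)c(OCc4ccccc4)c1)O2 | intermediate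
17 | 6,8-dibromo-tetra-O-benzyl-epicatechin-(4β→6)-8-bromo-4β-(2-ethoxyethoxy)-tetra-O-benzyl-epicatechin | C(c4ccccc4)Oc1c(Br)c(OCc4ccccc4)c2c(c1Br)O[C@H](c1ccc(OCc4ccccc4)c(OCc4ccccc4)c1)[C@H](O)[C@H]2c1c(OCc4ccccc4)c(Br)c2c(c1OCc4ccccc4)[C@H](OCCOCC)[C@@H](O)[C@@H](c1ccc(OCc4ccccc4)c(OCc4ccccc4)c1)O2 | intermediate
18 | 6,8-dibromo-tetra-O-benzyl-epicatechin-(4β→6)-8-bromo-tetra-O-benzyl-epicatechin-(4β→6)-8-bromo-tetra-O-benzyl-epicatechin | C(c4ccccc4)Oc1c(Br)c(OCc4ccccc4)c2c(c1Br)O[C@H](c1ccc(OCc4ccccc4)c(OCc4ccccc4)c1)[C@H](O)[C@H]2c1c(OCc4ccccc4)c(Br)c2c(c1OCc4ccccc4)[C@H](c1c(OCc4ccccc4)c(Br)c3c(c1OCc4ccccc4)C[C@@H](O)[C@@H](c1ccc(OCc4ccccc4)c(OCc4ccccc4)c1)O3)[C@@H](O)[C@@H](c1ccc(OCc4ccccc4)c(OCc4ccccc4)c1)O2 | intermediate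
19 | epicatechin-(4β→6)-epicatechin-(4β→6)-epicatechin, all units (2R,3R), both interflavan C4 (S) | Oc1cc(O)c2c(c1)O[C@H](c1ccc(O)c(O)c1)[C@H](O)[C@H]2c1c(O)cc2c(c1O)[C@H](c1c(O)cc3c(c1O)C[C@@H](O)[C@@H](c1ccc(O)c(O)c1)O3)[C@@H](O)[C@@H](c1ccc(O)c(O)c1)O2 | target

**Count.** Total steps: 14. Longest linear sequence: 12 steps (2, 3, 4, 5, 6, 7, 9, 10, 11, 12, 13, 14).

**Steps most likely to fail**

Step 5. The epoxy phenoxide may close 5-exo at the non-benzylic epoxide carbon before acid is added, the arylacetaldehyde may enolise and self-condense, or the acid opening may ionise and erode C2. The fallback sets out from 7 (with 3) and returns at 10; it accepts the 5-exo mode and keeps the ring expansion as a separate event. Ylide epoxidation is run under protic base (KOH, MeCN/H2O, rt) until the phenoxide has opened the epoxide completely to (S)-[(2R)-4,6-bis(benzyloxy)-2,3-dihydro-1-benzofuran-2-yl][3,4-bis(benzyloxy)phenyl]methanol F1. This carbinol is then isomerised with catalytic TsOH in aqueous 1,4-dioxane: the ring oxygen displaces the ionising benzylic hydroxyl to give a bicyclic aryloxiranium ion, and water opens it at the ring carbon under thermodynamic control (the oxiranium type of five-to-six ring expansion of 2-(1-hydroxyalkyl) cyclic ethers). Two inversions deliver 10 with the same configuration as the direct route.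

Step 12. Hydride abstraction may be slow on the hindered, bromine-deactivated dimer, or may occur at the doubly benzylic interflavan C4–H of the upper unit. The fallback sets out from 13 and returns at 18, so that no dimer is oxidised. Monomer 13 is oxidised (DDQ, 2-ethoxyethanol) to (2R,3R,4S)-8-bromo-5,7-bis(benzyloxy)-2-[3,4-bis(benzyloxy)phenyl]-4-(2-ethoxyethoxy)chroman-3-ol F2. F2 is coupled (Me3SiOTf, −78 °C) with an excess of 13 to the lower dimer 8-bromo-tetra-O-benzyl-epicatechin-(4β→6)-8-bromo-tetra-O-benzyl-epicatechin F3, whose only free ring A carbon is C6 of its upper unit. The capped monomer 15 is then coupled to F3 under the same conditions to give 18.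

Step 13. C-arylation at the hindered C6 of 13 may be slow, so the dimeric cation may instead eliminate to the flav-3-ene or be captured by adventitious water. The fallback sets out from 17 and returns at 18; it switches to thiophilic activation under neutral conditions. Dimer 17 is treated with 2,6-dimethylbenzenethiol and BF3·OEt2 (−78 °C), where the small soft thiol traps the cation efficiently to give 6,8-dibromo-tetra-O-benzyl-epicatechin-(4β→6)-8-bromo-4β-(2,6-dimethylphenylthio)-tetra-O-benzyl-epicatechin F4. F4 is then ionised with AgBF4 in CH2Cl2 in the presence of 13 and a hindered pyridine base to give 18.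

**Further compounds**
F1 | step 5 | (S)-[(2R)-4,6-bis(benzyloxy)-2,3-dihydro-1-benzofuran-2-yl][3,4-bis(benzyloxy)phenyl]methanol | C(c4ccccc4)Oc1cc(OCc4ccccc4)c2c(c1)O[C@H](C2)[C@@H](O)c1ccc(OCc4ccccc4)c(OCc4ccccc4)c1
F2 | step 12 | (2R,3R,4S)-8-bromo-5,7-bis(benzyloxy)-2-[3,4-bis(benzyloxy)phenyl]-4-(2-ethoxyethoxy)chroman-3-ol | C(c4ccccc4)Oc1cc(OCc4ccccc4)c2c(c1Br)O[C@H](c1ccc(OCc4ccccc4)c(OCc4ccccc4)c1)[C@H](O)[C@H]2OCCOCC
F3 | step 12 | 8-bromo-tetra-O-benzyl-epicatechin-(4β→6)-8-bromo-tetra-O-benzyl-epicatechin | C(c4ccccc4)Oc1cc(OCc4ccccc4)c2c(c1Br)O[C@H](c1ccc(OCc4ccccc4)c(OCc4ccccc4)c1)[C@H](O)[C@H]2c1c(OCc4ccccc4)c(Br)c2c(c1OCc4ccccc4)C[C@@H](O)[C@@H](c1ccc(OCc4ccccc4)c(OCc4ccccc4)c1)O2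
F4 | step 13 | 6,8-dibromo-tetra-O-benzyl-epicatechin-(4β→6)-8-bromo-4β-(2,6-dimethylphenylthio)-tetra-O-benzyl-epicatechin | C(c4ccccc4)Oc1c(Br)c(OCc4ccccc4)c2c(c1Br)O[C@H](c1ccc(OCc4ccccc4)c(OCc4ccccc4)c1)[C@H](O)[C@H]2c1c(OCc4ccccc4)c(Br)c2c(c1OCc4ccccc4)[C@H](Sc1c(C)cccc1C)[C@@H](O)[C@@H](c1ccc(OCc4ccccc4)c(OCc4ccccc4)c1)O2
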